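Readings and results come from a simulation for substances that don't exist.

Watch the side product.

| flask | electrophile | nucleophile | remark | time |
|---|---|---|---|---|
| south-west | 0.10 M | 0.12 M | run made earlier |  |
| west | 0.20 M | 0.12 M | run made earlier |  |
| ash | 0.10 M (fed, over 2.5 d) | 0.120 M | all else is in the flask from the start; the feed brings no volume worth counting | 3.0 d |
| cedar | 0.10 M | 0.120 M (fed, over 2.5 d) | all else is in the flask from the start; the feed brings no volume worth counting | 3.0 d |
| alder | 0.10 M | 0.120 M (fed, over 15 h) | all else is in the flask from the start; the feed brings no volume worth counting | 3.0 d |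
| maple | 0.10 M | 0.120 M | everything together at the start | 3.0 d |

- south-west (time / d: side product / %, target / %): 0.250: 9.3, 28.7; 0.417: 11.4, 36.5; 0.625: 15.1, 40.0; 1.04: 18.1, 44.1; 1.67: 23.3, 45.2; 3.00: 31.6, 43.7
- west (time / h: side product / %, target / %): 0.500: 1.8, 5.2; 1.00: 2.6, 6.4; 1.50: 4.6, 9.4; 2.50: 5.7, 13.1; 4.00: 9.0, 16.2; 8.00: 13.3, 19.7

(scatter of a reading: 0.5 percentage points)

- percent here means electrophile units held: one side product counts as two
- the numbers in the tables scatter with a standard deviation of 0.5 percentage points
- a reading or a percentage of target counts all its forms, free or not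

1. the flask that comes out highest in amount of side product, in percent of the electrophile charged; "all alike" if 1.5 percentage points covers them all (ash / cedar / alder / maple / all alike)
2. amount of side product at the end, in percent of the electrophile charged, ash
3. amount of side product at the end, in percent of the electrophile charged, cedar
4. amount of side product at the end, in percent of the electrophile charged, alder
5. amount of side product at the end, in percent of the electrophile charged, maple

In the south-west run, divide the side product's rate by the mean electrophile fraction over the same stretch, the fraction at any reading being the charge minus side product and target. Up to 0.250 d the rate is 0.372 d⁻¹. From 1.04 d to 3.00 d, with target standing at 44.1 % and 43.7 %, it is 0.0689 d⁻¹.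

early: 0.372 d⁻¹ / 81.0 % = 0.459 d⁻¹

The late stretch runs from a fraction of 37.8 % to one of 24.7 %.

late: 0.0689 d⁻¹ / 31.2 % = 0.220 d⁻¹

The rate slowed by a factor of 5.40: the electrophile fraction gives 2.60 and the falling constant gives 2.09. Held for 3.0 d, the early rate makes 112 % of the charge, yet the run reached 31.6 %.

Carry the late value, the side-product constant: side product made per day per whole fraction of electrophile, a pseudo-first-order constant, read with the scatter of 0.5 percentage points. The west run, with target still rising from 13.1 % to 19.7 %, reads 0.448 d⁻¹, close to the early value. For the slow feeds I assume the late value, 0.220 d⁻¹.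

Suppose cedar's electrophile falls steadily during the feed to 24.7 %. Suppose ash's climbs from none to what the highest south-west target reading and its own side product leave, 43.0 %, and stays there.

cedar: 0.220 d⁻¹ × (62.3 % × 2.5 d + 24.7 % × 0.500 d) = 37.1 %

ash: 0.220 d⁻¹ × 43.0 % × (1.25 d + 0.500 d) = 16.6 %

Maple repeats the south-west run, so 31.6 %. Alder's feed lasts a quarter of cedar's, so I place alder that far from maple towards cedar, at 33.0 %.

The forecast, which lies below this reckoning at cedar and above it at ash, named cedar highest with 20 % for ash, 34 % for cedar, 32 % for alder and 31 % for maple, holding that “starved nucleophile keeps electrophile high slightly longer”.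

Cedar comes out highest at 40.8 %, against 17.5 % for ash, 33.4 % for alder and 31.2 % for maple.

    electrophile + nucleophile → acid set free + target (k = 0.841 M⁻¹ h⁻¹)
    nucleophile + acid set free ⇌ protonated nucleophile, settled at all times (K = 25000 M⁻¹)
    crystals ⇌ target, rate k3*(cs3 - [target]) while solid is left; crystals form when [target] > cs3 (solubility = 1.10 mM, k = 3.71 h⁻¹)
    electrophile + target → side product (k = 4.12 M⁻¹ h⁻¹)

Over the first 2.5 d, cedar's electrophile averaged 67.6 % of the charge, and 0.220 d⁻¹ times that over 2.5 d gives 37.2 %, while the flask held 37.3 % of side product at 2.50 d. In ash, the electrophile went from 40.7 % to 34.7 % over the last 0.500 d, so 0.220 d⁻¹ gives 4.1 points, and the flask gained 4.2 points.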